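## Structural features

The target is a flavanone. Benzene ring A (C4a–C8a) is fused to the dihydropyranone ring C (O1, C2, C3, C4), and the 3,4-dimethoxyphenyl ring B hangs on C2. Ring A carries methoxy groups at C5, C7 and C8, so only C6 bears hydrogen. C2 (S) is the only stereocentre and has no stereogenic neighbour, so the whole stereochemical problem is absolute control at one benzylic, oxygen-bearing carbon. That carbon is fragile in two ways: as the β-carbon of the C4 ketone its C2–O1 bond opens under base (E1cB) to a 2'-hydroxychalcone that recloses as racemate, and as a p-alkoxybenzylic ether it ionises under acid. The methyl ethers are robust, but they make both arenes electron-rich. A benzylic oxygen at C4 therefore ionises just as easily, and C8a, flanked by C8–OMe and C4a, is a hindered, electron-rich aryl carbon. The real difficulty is not the 1,3-diarylpropane skeleton but closing ring C without breaking or labilising the C2–O bond and without letting base meet the finished β-aryloxy ketone. The key step exploits the fact that O1 bridges an sp2 carbon of ring A (C8a) and the stereocentre C2: if the oxygen stays on C2 and the new bond is made to C8a, the configuration at C2 is a spectator, and C4 can be held as a protected alcohol until the end.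

## Logic of the disconnections

11 to 10: no skeletal bond is cut; the C4 carbonyl is retraced to a C4 carbinol. Without the ketone the C2–O1 bond has no E1cB exit, so the ring can be closed under base. The gain is that the configuration at C4 becomes irrelevant, and 10 and everything before it may be a pair of C4 epimers. The forward oxidation must be neutral, buffered and unable to touch C2.

10 to 9: the C4 O–H bond is retraced to O–Si. During ring closure a free C4 hydroxyl could bind palladium and lose its own β-hydrogen, or take over the triflyl group from the neighbouring oxygen through a six-membered transfer. The silyl ether removes both paths. The forward step must cleave a hindered silyl ether without acid, because C4 next to ring A ionises readily.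

9 to 8: the O1–C8a bond is cut. This opens ring C to an acyclic aryl triflate carrying a free secondary carbinol, and the stereocentre becomes an ordinary benzylic alcohol. Cutting here, and not at O1–C2, means the forward step never makes or breaks a bond at the ionisable carbon. The demand is a palladium C–O coupling at a flanked, electron-rich aryl triflate in which reductive elimination outruns β-hydride elimination.

8 to 7: the C–H bond at the carbinol is retraced to a ketone. Catalytic reduction of an aryl ketone is the most dependable way to set an isolated benzylic carbinol, and it places the stereo-determining step directly before the ring closure. The demand is that the catalyst overrides the remote C1 centre in both enantiomers of 7.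

7 to 6: the Si–O bond is cut. At this stage the hydroxyl at the future C4 is the only one in the molecule, so it is silylated without any orthogonal protection. The demand is silylation of a hindered β-hydroxy ketone without β-elimination.

6 to 3 and 4 (through 5): the C3–C4 bond is cut as an aldol. This polarity is chosen on purpose. It puts the aldol stereocentre on C4, which is later destroyed, so the aldol may be racemic. It also puts the ketone on C2, where the reduction sets the permanent centre. The opposite polarity (enolisable ketone on ring A, aldehyde on ring B) would make the aldol carbon the permanent stereocentre, require an enantioselective aldol, and force the carbinol to be masked and unmasked around the reduction and silylation of C4. The demand is an enolate addition to a hindered aldehyde without retro-aldol, dehydration or attack on the triflate.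

3 to 1 and 2: the O–S bond is cut. The triflate goes on first because it doubles as the phenol protecting group for steps 2 to 4 and as the coupling handle for step 5. It must survive an enolate, a silyl triflate and borane.

## Other disconnections considered

Alternative 1: The cut runs through two bonds of ring C at once, O1–C8a and C4–C4a, leaving an aryne of ring A and the open-chain hydroxy Weinreb amide A2.
- Forward step: i-PrMgCl·LiCl would turn the iodo triflate A3 into the aryne and deprotonate A2. The alkoxide would add at the aryne carbon that becomes C8a (next to boron, remote from the C5 methoxy group). The carbanion left at C4a would be trapped by the amide to give flavanone A1.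
- In its favour: ring C and the C4 carbonyl arrive in one operation, with no protecting group and no redox change at C4. Like the chosen plan it makes the aryl–oxygen bond and leaves C2–O alone, so on retention at C2 the two are equal. On convergence and on oxidation-state economy at C4 it is the better plan.
- Against it here: C8 leaves the key step as a boronate, so oxidation and O-methylation must follow on a base-sensitive flavanone. A3 is a pentasubstituted arene that needs several steps, whereas the chosen plan buys ring A fully oxygenated. Addition of a secondary alkoxide to an aryne is not a strong reaction, and its regiochemistry rests on two directing effects.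
- Comparison: the chosen plan fixes regiochemistry by the position of the triflate and has close precedent for the ring-closing etherification. Two steps follow the key step in both plans; before it the alternative is probably longer.

Alternative 2: The cut is the C3–C4 bond, retraced as a C3=C4 double bond, leaving the aryl allyl ether A5 with a vinyl group at C2 and a silyl enol ether on ring A.
- Forward step: RuCl2(=CHPh)(PCy3)(H2IMes) (second-generation Grubbs catalyst) would initiate at the vinyl group and close onto the 1,1-disubstituted enol ether with loss of ethylene, giving the 4-silyloxy-2H-chromene A4. Mild hydrolysis of A4 would give the target.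
- In its favour: the C4 oxidation level is correct throughout, no redox step is needed, and only one step follows the key step. On step economy this alternative is better than the chosen plan.
- Against it here: A5 needs the O1–C2 bond made enantioselectively by allylic etherification of a hindered, hydrogen-bonded phenol. C2–H in A5 is at once allylic, benzylic and α to oxygen, so three paths to loss of configuration exist that the chosen plan lacks: alkene migration by hydride species formed from the catalyst, ionisation of the aryl allyl ether, and reversible 6π ring-opening of A4 to an o-quinone methide. Metathesis onto an enol ether flanked by a 2,6-disubstituted arene is also sterically demanding.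
- Comparison: the alternative is shorter; the chosen plan keeps C2 as a plain saturated carbinol or ether from the moment it is set. On the use of simple ring A and ring B building blocks the two are equal.

Alternative 3: Ring A itself is dismantled. The C4a–C5 bond is cut (and, one step earlier, C8–C8a), leaving the 4-hydroxycyclobutenone A7 that carries ring C as a dihydropyran.
- Forward step: heating A7 would open the four-membered ring to a dienylketene whose terminal alkene is the enol-ether double bond of the dihydropyran. 6π electrocyclisation joins the ketene carbon (future C5) to C4a, and tautomerisation gives hydroquinone A6.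
- In its favour: no metal is needed, the cascade is predictable, and the oxygen pattern of ring A is fixed by the regiochemistry of addition to the squarate-derived dione. It delivers C5–OH and C8–OH differentiated from C7–OMe, so for analogues with free or differently alkylated C5 and C8 oxygens it would be the best of the plans.
- Against it here: the permethylated ring A can be bought, so the cascade builds what is available. A6 is an air-sensitive hydroquinone whose C5–OH sits ortho to the C4 silyl ether, and it must be bis-methylated before desilylation and oxidation, giving three steps after the key step against two. Ring C with both C2 and C4 stereocentres must be made first, so a centre that is later discarded has to be controlled.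
- Comparison: in mechanistic predictability the two ring closures are about equal; in step count and in where the effort is spent the chosen plan is better.

Key step: step 5

Assumption: aldehyde 1 and ketone 4 are bought as catalogue compounds; 1 carries the same ring A oxygenation as the common flavonoid building blocks.

Remark: the stereodescriptors were checked and are consistent: C2 of 11 is S, ring closure at C8a retains the carbinol configuration, and C4 is erased in step 7. Compounds 8, 9 and 10 are therefore carried as pairs of C4 epimers (chromane numbering), of which the (1R,3S) member of 8 and the (2S,4R) member of 9 are the 2,4-trans ones.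

Step 1
Reactants: 1 2-hydroxy-3,4,6-trimethoxybenzaldehyde; 2 trifluoromethanesulfonic anhydride
Product: 3 2-formyl-3,5,6-trimethoxyphenyl trifluoromethanesulfonate
Conditions: pyridine, CH2Cl2, 0 °C to rt
Reagents that add atoms: none
Why: O-sulfonylation of a phenol; the very electrophilic anhydride should acylate even this hydrogen-bonded, flanked phenol, and pyridine takes up the acid. The triflate masks the phenol through steps 2 to 4 and is the coupling handle of step 5.

Step 2
Reactants: 4 1-(3,4-dimethoxyphenyl)ethan-1-one; 3 2-formyl-3,5,6-trimethoxyphenyl trifluoromethanesulfonate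
Product: 6 2-[3-(3,4-dimethoxyphenyl)-1-hydroxy-3-oxopropyl]-3,5,6-trimethoxyphenyl trifluoromethanesulfonate (racemic), via lithium 1-(3,4-dimethoxyphenyl)ethenolate 5 (not isolated)
Conditions: LiN(SiMe3)2, THF, −78 °C; then 3, −78 °C; AcOH quench at −78 °C
Reagents that add atoms: lithium bis(trimethylsilyl)amide, [Li+].C[Si](C)(C)[N-][Si](C)(C)C (supplies the lithium of 5 only)
Why: aldol addition of a preformed lithium enolate to a non-enolisable aldehyde forms the C3–C4 bond. The new centre (future C4) is left racemic on purpose because step 7 destroys it. The cold acidic quench should prevent retro-aldol, dehydration and transfer of the triflyl group to the new alkoxide.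

Step 3
Reactants: 6 2-[3-(3,4-dimethoxyphenyl)-1-hydroxy-3-oxopropyl]-3,5,6-trimethoxyphenyl trifluoromethanesulfonate (racemic)
Product: 7 2-[1-(tert-butyldimethylsilyloxy)-3-(3,4-dimethoxyphenyl)-3-oxopropyl]-3,5,6-trimethoxyphenyl trifluoromethanesulfonate (racemic)
Conditions: TBSOTf, 2,6-lutidine, CH2Cl2, −78 to −20 °C
Reagents that add atoms: tert-butyldimethylsilyl trifluoromethanesulfonate, CC(C)(C)[Si](C)(C)OS(=O)(=O)C(F)(F)F
Why: silylation of a hindered secondary alcohol with a silyl triflate and a hindered, non-nucleophilic base. It is the only hydroxyl present, so no selectivity is needed, and the low temperature should suppress β-elimination.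

Step 4
Reactants: 7 2-[1-(tert-butyldimethylsilyloxy)-3-(3,4-dimethoxyphenyl)-3-oxopropyl]-3,5,6-trimethoxyphenyl trifluoromethanesulfonate (racemic)
Product: 8 2-[(3S)-1-(tert-butyldimethylsilyloxy)-3-(3,4-dimethoxyphenyl)-3-hydroxypropyl]-3,5,6-trimethoxyphenyl trifluoromethanesulfonate ((1R,3S) and (1S,3S) epimers)
Conditions: (R)-2-methyl-CBS-oxazaborolidine (20 mol%), BH3·SMe2, THF, −20 °C; MeOH quench
Reagents that add atoms: none
Why: Corey–Bakshi–Shibata reduction: the ketone binds the ring boron anti to its aryl group, and the nitrogen-bound borane delivers hydride to the Re face, giving the 3S carbinol in the same sense in which the (R)-catalyst gives (S)-1-phenylethanol. Catalyst control should dominate the remote, weakly biasing silyloxy centre, so both enantiomers of 7 should end as 3S.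

Step 5
Reactants: 8 2-[(3S)-1-(tert-butyldimethylsilyloxy)-3-(3,4-dimethoxyphenyl)-3-hydroxypropyl]-3,5,6-trimethoxyphenyl trifluoromethanesulfonate ((1R,3S) and (1S,3S) epimers)
Product: 9 (2S)-4-(tert-butyldimethylsilyloxy)-2-(3,4-dimethoxyphenyl)-5,7,8-trimethoxychromane ((2S,4R) and (2S,4S) epimers)
Conditions: Pd(OAc)2 (5 mol%), 2-(di-tert-butylphosphino)-1,1'-binaphthyl (7.5 mol%), Cs2CO3 (1.5 equiv), toluene, 80 °C
Reagents that add atoms: none
Why: Pd(OAc)2 is reduced in the flask to zerovalent palladium, which, carrying one bulky di-tert-butylbiarylphosphine, inserts into the C8a–OTf bond; Cs2CO3 deprotonates the only free hydroxyl, and the C2 alkoxide replaces triflate on divalent palladium to give a seven-membered chelate in which the metal holds C8a and the C2 oxygen. C–O reductive elimination from this chelate forms O1–C8a, closes ring C as a six-membered cyclic ether and returns zerovalent palladium. The closest known reaction type is the palladium-catalysed intramolecular etherification of aryl halides and sulfonates with secondary alcohols to chromans (Buchwald–Hartwig C–O coupling). No stereocentre is created: the C2–O bond is neither made nor broken, so the S configuration from step 4 is carried over, which a closure by substitution at the ionisable benzylic carbon could not guarantee. The selectivity needed is reductive elimination ahead of β-hydride elimination from the C2 alkoxide, which would oxidise the carbinol and reduce the aryl–palladium bond; the steric pressure of the ligand and the favourable ring size should secure it. The C4 oxygen is silylated so that it can neither bind palladium and lose its own β-hydrogen nor accept the triflyl group, and both C4 epimers can reach the chelate. Oxidative addition at the flanked, electron-rich triflate is expected to be the slow step, hence the electron-rich ligand, the weakly nucleophilic carbonate base and a non-polar solvent that hold back S–O cleavage of the triflate.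

Step 6
Reactants: 9 (2S)-4-(tert-butyldimethylsilyloxy)-2-(3,4-dimethoxyphenyl)-5,7,8-trimethoxychromane ((2S,4R) and (2S,4S) epimers)
Product: 10 (2S)-2-(3,4-dimethoxyphenyl)-5,7,8-trimethoxychroman-4-ol (both C4 epimers)
Conditions: n-Bu4NF, THF, 0 °C to rt; aqueous work-up
Reagents that add atoms: none
Why: fluoride-induced cleavage of the Si–O bond under basic, acid-free conditions, so the C4–O bond next to electron-rich ring A should not ionise. With no ketone present, base cannot open the C2–O1 bond.

Step 7
Reactants: 10 (2S)-2-(3,4-dimethoxyphenyl)-5,7,8-trimethoxychroman-4-ol (both C4 epimers)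
Product: 11 (2S)-2-(3,4-dimethoxyphenyl)-5,7,8-trimethoxychroman-4-one
Conditions: Dess–Martin periodinane, pyridine, CH2Cl2, 0 °C to rt
Reagents that add atoms: none
Why: Dess–Martin oxidation (ligand exchange at iodine, then loss of the C4 hydrogen) converts both C4 epimers into the same ketone. The pyridine buffer keeps acetic acid from ionising C4, and the medium is too weakly basic to open the β-aryloxy ketone, so C2 should stay S.

Compound list
1 | 2-hydroxy-3,4,6-trimethoxybenzaldehyde | O=Cc1c(OC)cc(OC)c(OC)c1O | starting material
2 | trifluoromethanesulfonic anhydride | O=S(=O)(OS(=O)(=O)C(F)(F)F)C(F)(F)F | starting material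
3 | 2-formyl-3,5,6-trimethoxyphenyl trifluoromethanesulfonate | O=Cc1c(OC)cc(OC)c(OC)c1OS(=O)(=O)C(F)(F)F | intermediate
4 | 1-(3,4-dimethoxyphenyl)ethan-1-one | CC(=O)c1ccc(OC)c(OC)c1 | starting material
5 | lithium 1-(3,4-dimethoxyphenyl)ethenolate | [Li+].[O-]C(=C)c1ccc(OC)c(OC)c1 | intermediate
6 | 2-[3-(3,4-dimethoxyphenyl)-1-hydroxy-3-oxopropyl]-3,5,6-trimethoxyphenyl trifluoromethanesulfonate, racemic | COc1ccc(C(=O)CC(O)c2c(OC)cc(OC)c(OC)c2OS(=O)(=O)C(F)(F)F)cc1OC | intermediate
7 | 2-[1-(tert-butyldimethylsilyloxy)-3-(3,4-dimethoxyphenyl)-3-oxopropyl]-3,5,6-trimethoxyphenyl trifluoromethanesulfonate, racemic | COc1ccc(C(=O)CC(O[Si](C)(C)C(C)(C)C)c2c(OC)cc(OC)c(OC)c2OS(=O)(=O)C(F)(F)F)cc1OC | intermediate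
8 | 2-[(3S)-1-(tert-butyldimethylsilyloxy)-3-(3,4-dimethoxyphenyl)-3-hydroxypropyl]-3,5,6-trimethoxyphenyl trifluoromethanesulfonate, (1R,3S) and (1S,3S) epimers, C1 left open in the SMILES | COc1ccc([C@@H](O)CC(O[Si](C)(C)C(C)(C)C)c2c(OC)cc(OC)c(OC)c2OS(=O)(=O)C(F)(F)F)cc1OC | intermediate
9 | (2S)-4-(tert-butyldimethylsilyloxy)-2-(3,4-dimethoxyphenyl)-5,7,8-trimethoxychromane, (2S,4R) and (2S,4S) epimers, C4 left open in the SMILES | COc1ccc([C@@H]2CC(O[Si](C)(C)C(C)(C)C)c3c(OC)cc(OC)c(OC)c3O2)cc1OC | intermediate
10 | (2S)-2-(3,4-dimethoxyphenyl)-5,7,8-trimethoxychroman-4-ol, both C4 epimers, C4 left open in the SMILES | COc1ccc([C@@H]2CC(O)c3c(OC)cc(OC)c(OC)c3O2)cc1OC | intermediate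
11 | (2S)-2-(3,4-dimethoxyphenyl)-5,7,8-trimethoxychroman-4-one | COc1ccc([C@@H]2CC(=O)c3c(OC)cc(OC)c(OC)c3O2)cc1OC | target

Total step count: 7. Longest linear sequence: 7 steps (1 to 11); ketone 4 enters in step 2.

Least certain steps

Step 5 (key step). The most likely failure is that oxidative addition at the flanked, electron-rich triflate is too slow. Then cleavage of the S–O bond by alkoxide or carbonate (loss of the triflyl group), or β-hydride elimination at the palladium-bound alkoxide with reduction of the aryl carbon, overtakes ring closure. The fallback forms the other ether bond, O1–C2, with inversion. It sets out from 7: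
- Reduction with the (S)-oxazaborolidine and BH3·SMe2 should give the 3R carbinol, 2-[(3R)-1-(tert-butyldimethylsilyloxy)-3-(3,4-dimethoxyphenyl)-3-hydroxypropyl]-3,5,6-trimethoxyphenyl trifluoromethanesulfonate F1.
- Et4NOH in dioxane cleaves the triflate to the phenol, (1R)-3-(tert-butyldimethylsilyloxy)-1-(3,4-dimethoxyphenyl)-3-(2-hydroxy-3,4,6-trimethoxyphenyl)propan-1-ol F2.
- Mitsunobu closure (PPh3, DIAD, THF, 0 °C) attacks C2 with the phenol oxygen with inversion and comes back to the route at 9.
- The weak point is partial ionisation at the p-alkoxybenzylic carbon, so the enantiomeric purity of 9 would have to be checked at once.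

Step 2. What may go wrong is retro-aldol on warming, E1cB loss of water from the aldolate, or migration of the triflyl group from the phenol oxygen to the neighbouring alkoxide. The fallback makes the C3–C4 bond as an alkene, which cannot revert, and adds the C4 oxygen afterwards. It sets out from 1 and 4:
- Claisen–Schmidt condensation (KOH, EtOH) should give (E)-1-(3,4-dimethoxyphenyl)-3-(2-hydroxy-3,4,6-trimethoxyphenyl)prop-2-en-1-one F3.
- Triflation with 2 and pyridine gives 2-[(E)-3-(3,4-dimethoxyphenyl)-3-oxoprop-1-en-1-yl]-3,5,6-trimethoxyphenyl trifluoromethanesulfonate F4.
- Copper-catalysed conjugate borylation (CuCl, NaOt-Bu, Xantphos, B2pin2, MeOH, THF) gives 2-[3-(3,4-dimethoxyphenyl)-3-oxo-1-(4,4,5,5-tetramethyl-1,3,2-dioxaborolan-2-yl)propyl]-3,5,6-trimethoxyphenyl trifluoromethanesulfonate F5.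
- Oxidation of the C–B bond with NaBO3·4H2O in THF/H2O comes back to the route at 6.

Step 3. What may go wrong is β-elimination of the aldol under base, ionisation of the benzylic carbinol by the Lewis-acidic silyl triflate, or slow silylation at the flanked position. The fallback lets the silyl group arrive with the C–C bond, so that no free β-hydroxy ketone exists. It sets out from 4 and 3:
- TBSOTf and Et3N convert 4 into tert-butyl{[1-(3,4-dimethoxyphenyl)ethenyl]oxy}dimethylsilane F6.
- A Mukaiyama aldol addition of F6 to 3 catalysed by HNTf2 (CH2Cl2, −78 °C) proceeds with transfer of the silyl group to the aldol oxygen and comes back to the route at 7.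

Step 4. What may go wrong is incomplete catalyst control in the half of racemic 7 whose C1 centre opposes the catalyst, or an uncatalysed background reduction. Either would erode the enantiomeric purity at C2, and this becomes visible only after step 7. The fallback changes the mode of stereo-induction from borane delivery on a Lewis-acidic boron to outer-sphere transfer hydrogenation: RuCl(p-cymene)[(S,S)-TsDPEN] with HCO2H/Et3N recognises the aryl ring of the ketone and is known to give S carbinols from aryl alkyl ketones. It sets out from 7 and comes back at 8 with no new compound (F0). If needed, the two C1 epimers of 8, being diastereomers, can be separated so that only the stereochemically clean one is carried on.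

Further compounds
F1 | step 5 | 2-[(3R)-1-(tert-butyldimethylsilyloxy)-3-(3,4-dimethoxyphenyl)-3-hydroxypropyl]-3,5,6-trimethoxyphenyl trifluoromethanesulfonate, both C1 epimers | COc1ccc([C@H](O)CC(O[Si](C)(C)C(C)(C)C)c2c(OC)cc(OC)c(OC)c2OS(=O)(=O)C(F)(F)F)cc1OC
F2 | step 5 | (1R)-3-(tert-butyldimethylsilyloxy)-1-(3,4-dimethoxyphenyl)-3-(2-hydroxy-3,4,6-trimethoxyphenyl)propan-1-ol, both C3 epimers | COc1ccc([C@H](O)CC(O[Si](C)(C)C(C)(C)C)c2c(OC)cc(OC)c(OC)c2O)cc1OC
F3 | step 2 | (E)-1-(3,4-dimethoxyphenyl)-3-(2-hydroxy-3,4,6-trimethoxyphenyl)prop-2-en-1-one | COc1ccc(C(=O)/C=C/c2c(OC)cc(OC)c(OC)c2O)cc1OC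
F4 | step 2 | 2-[(E)-3-(3,4-dimethoxyphenyl)-3-oxoprop-1-en-1-yl]-3,5,6-trimethoxyphenyl trifluoromethanesulfonate | COc1ccc(C(=O)/C=C/c2c(OC)cc(OC)c(OC)c2OS(=O)(=O)C(F)(F)F)cc1OC
F5 | step 2 | 2-[3-(3,4-dimethoxyphenyl)-3-oxo-1-(4,4,5,5-tetramethyl-1,3,2-dioxaborolan-2-yl)propyl]-3,5,6-trimethoxyphenyl trifluoromethanesulfonate, racemic | COc1ccc(C(=O)CC(B2OC(C)(C)C(C)(C)O2)c3c(OC)cc(OC)c(OC)c3OS(=O)(=O)C(F)(F)F)cc1OC
F6 | step 3 | tert-butyl{[1-(3,4-dimethoxyphenyl)ethenyl]oxy}dimethylsilane | C=C(O[Si](C)(C)C(C)(C)C)c1ccc(OC)c(OC)c1
F0 | step 4 | none | none
A1 | alternative 1 | (2S)-2-(3,4-dimethoxyphenyl)-5,7-dimethoxy-8-(4,4,5,5-tetramethyl-1,3,2-dioxaborolan-2-yl)chroman-4-one | COc1ccc([C@@H]2CC(=O)c3c(OC)cc(OC)c(B4OC(C)(C)C(C)(C)O4)c3O2)cc1OC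
A2 | alternative 1 | (3S)-3-(3,4-dimethoxyphenyl)-3-hydroxy-N-methoxy-N-methylpropanamide | COc1ccc([C@@H](O)CC(=O)N(C)OC)cc1OC
A3 | alternative 1 | 2-iodo-3,5-dimethoxy-6-(4,4,5,5-tetramethyl-1,3,2-dioxaborolan-2-yl)phenyl trifluoromethanesulfonate | COc1cc(OC)c(B2OC(C)(C)C(C)(C)O2)c(OS(=O)(=O)C(F)(F)F)c1I
A4 | alternative 2 | (2S)-4-(tert-butyldimethylsilyloxy)-2-(3,4-dimethoxyphenyl)-5,7,8-trimethoxy-2H-chromene | COc1ccc([C@@H]2C=C(O[Si](C)(C)C(C)(C)C)c3c(OC)cc(OC)c(OC)c3O2)cc1OC
A5 | alternative 2 | tert-butyl{[1-(2-{[(1S)-1-(3,4-dimethoxyphenyl)prop-2-en-1-yl]oxy}-3,4,6-trimethoxyphenyl)ethenyl]oxy}dimethylsilane | COc1ccc([C@H](C=C)Oc2c(OC)c(OC)cc(OC)c2C(=C)O[Si](C)(C)C(C)(C)C)cc1OC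
A6 | alternative 3 | (2S,4S)-4-(tert-butyldimethylsilyloxy)-2-(3,4-dimethoxyphenyl)-7-methoxychromane-5,8-diol | COc1ccc([C@@H]2C[C@H](O[Si](C)(C)C(C)(C)C)c3c(O)cc(OC)c(O)c3O2)cc1OC
A7 | alternative 3 | 4-[(2S,4S)-4-(tert-butyldimethylsilyloxy)-2-(3,4-dimethoxyphenyl)-3,4-dihydro-2H-pyran-6-yl]-4-hydroxy-3-methoxycyclobut-2-en-1-one, either configuration at the cyclobutenone carbinol | COc1ccc([C@@H]2C[C@H](O[Si](C)(C)C(C)(C)C)C=C(C3(O)C(OC)=CC3=O)O2)cc1OC
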